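Ring C (O1; C2 bearing ring A; C4–OH; C6 bearing the C7–C8 chain to ring B) is disconnected at C2–C3. The precursor 14 is the ring A benzylic ether of an (S)-configured C6 carbinol carrying an enol acetate, with ring A's O3/O4 tied as a diphenylmethylene acetal and ring B as its pivalate. The key step exploits the C2–H bond, which is benzylic to ring A, para to its conjugated 4-oxygen and adjacent to O1: DDQ abstracts it as hydride and the enol acetate adds to the oxocarbenium ion, so one operation forms C2–C3, closes ring C, sets C2 (2,6-cis) and unveils the C4 ketone. Axial-selective reduction and deprotection follow.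

Key step: step 10

Remark: the facial sense of step 4 is assigned by analogy with aromatic aldehydes under the same catalyst; configuration and enantiomeric purity of 8 would be checked (chiral HPLC, MTPA esters) before it is carried on, and the (S)-catalyst used if the sense proves opposite.

Step 1
Reactants: 1 eugenol (4-allyl-2-methoxyphenol)
Product: 2 4-allyl-2-methoxyphenyl pivalate
Conditions: PivCl, Et3N, 4-(dimethylamino)pyridine (cat.), CH2Cl2, 0 °C to rt
Reagents that add atoms: pivaloyl chloride, CC(C)(C)C(Cl)=O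
Why: Acylation of the phenol (nucleophile-catalysed esterification) should be clean, and the pivalate both survives every step up to step 11 and lowers the electron density of ring B for the key step.

Step 2
Reactants: 2 4-allyl-2-methoxyphenyl pivalate
Product: 4 4-(3-hydroxypropyl)-2-methoxyphenyl pivalate, via B-alkyl-9-BBN adduct 3 (not isolated)
Conditions: 9-BBN, THF, 0 °C to rt; then NaBO3·4H2O, H2O, rt
Reagents that add atoms: sodium perborate (NaBO3, used as the tetrahydrate; oxygen source), [Na+].[O-]OB=O
Why: Hydroboration–oxidation with 9-BBN places boron on the terminal carbon of the allyl group (anti-Markovnikov), and the mild perborate oxidation should spare the aryl pivalate.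

Step 3
Reactants: 4 4-(3-hydroxypropyl)-2-methoxyphenyl pivalate
Product: 5 2-methoxy-4-(3-oxopropyl)phenyl pivalate
Conditions: 2,2,6,6-tetramethylpiperidin-1-oxyl (cat.), PhI(OAc)2, CH2Cl2, rt
Reagents that add atoms: none
Why: The oxoammonium-mediated alcohol oxidation (nitroxyl catalyst with PhI(OAc)2 as terminal oxidant) stops at the aldehyde under non-basic conditions that leave the ester and the arene alone.

Step 4
Reactants: 5 2-methoxy-4-(3-oxopropyl)phenyl pivalate; 6 allenylboronic acid pinacol ester
Product: 8 4-[(S)-3-hydroxyhex-5-yn-1-yl]-2-methoxyphenyl pivalate, via homopropargylic pinacol borate 7 (not isolated)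
Conditions: (R)-3,3'-bis(2,4,6-triisopropylphenyl)-1,1'-binaphthyl-2,2'-diyl hydrogen phosphate (10 mol%), 4 Å MS, toluene, −20 °C; aqueous work-up
Reagents that add atoms: none
Why: Chiral phosphoric acid-catalysed allenylboration (asymmetric propargylation through a six-membered chair-like transition state with transposition of the allenyl group, the acid hydrogen-bonded to a boronate oxygen and to the formyl hydrogen) should deliver the propargyl group to the Re face of the aldehyde and so set the (S) carbinol that becomes C6.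

Step 5
Reactants: 9 3,4-dihydroxy-5-methoxybenzaldehyde
Product: 10 7-methoxy-2,2-diphenyl-1,3-benzodioxole-5-carbaldehyde
Conditions: Ph2CCl2, Ph2O, 175 °C
Reagents that add atoms: dichlorodiphenylmethane, ClC(Cl)(c1ccccc1)c1ccccc1
Why: Thermal ketalisation of the catechol (diphenylmethylene acetal formation, HCl driven off) ties O3 and O4 of ring A into a five-membered ring, which holds the 4-oxygen lone pair in conjugation with the arene (an open 4-alkoxy group flanked by two oxygens twists out of plane) and gives a protecting group with no C–H bond for an oxidant to attack.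

Step 6
Reactants: 10 7-methoxy-2,2-diphenyl-1,3-benzodioxole-5-carbaldehyde
Product: 11 (7-methoxy-2,2-diphenyl-1,3-benzodioxol-5-yl)methanol
Conditions: NaBH4, MeOH/THF, 0 °C
Reagents that add atoms: none
Why: Borohydride reduction of the aryl aldehyde is chemoselective and leaves the acetal untouched.

Step 7
Reactants: 11 (7-methoxy-2,2-diphenyl-1,3-benzodioxol-5-yl)methanol
Product: 12 (7-methoxy-2,2-diphenyl-1,3-benzodioxol-5-yl)methyl 2,2,2-trichloroacetimidate
Conditions: Cl3CCN, 1,8-diazabicyclo[5.4.0]undec-7-ene (cat.), CH2Cl2, 0 °C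
Reagents that add atoms: trichloroacetonitrile, N#CC(Cl)(Cl)Cl
Why: Base-catalysed addition of the benzylic alcohol to trichloroacetonitrile (trichloroacetimidate formation) is the standard activation of an electron-rich benzyl alcohol for acid-catalysed etherification.

Step 8
Reactants: 8 4-[(S)-3-hydroxyhex-5-yn-1-yl]-2-methoxyphenyl pivalate; 12 (7-methoxy-2,2-diphenyl-1,3-benzodioxol-5-yl)methyl 2,2,2-trichloroacetimidate
Product: 13 2-methoxy-4-{(S)-3-[(7-methoxy-2,2-diphenyl-1,3-benzodioxol-5-yl)methoxy]hex-5-yn-1-yl}phenyl pivalate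
Conditions: camphor-10-sulfonic acid (cat.), CH2Cl2, 0 °C to rt
Reagents that add atoms: none
Why: Acid-catalysed benzylation with the trichloroacetimidate goes through the stabilised ring A benzylic cation under conditions an aryl pivalate tolerates (a Williamson ether synthesis would not), and because the carbinol C–O bond is never broken the (S) configuration is retained.

Step 9
Reactants: 13 2-methoxy-4-{(S)-3-[(7-methoxy-2,2-diphenyl-1,3-benzodioxol-5-yl)methoxy]hex-5-yn-1-yl}phenyl pivalate
Product: 14 (S)-4-[(7-methoxy-2,2-diphenyl-1,3-benzodioxol-5-yl)methoxy]-6-[3-methoxy-4-(pivaloyloxy)phenyl]hex-1-en-2-yl acetate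
Conditions: AcOH, [RuCl2(p-cymene)]2 (2 mol%), P(2-furyl)3 (4 mol%), Na2CO3 (4 mol%), toluene, 80 °C
Reagents that add atoms: acetic acid, CC(=O)O
Why: Ruthenium-catalysed Markovnikov hydroacyloxylation of the terminal alkyne (addition of acetic acid, with the furylphosphine/carbonate pair steering the carboxylate to the internal carbon) gives the 2-acetoxy-1-alkene without touching ether, ester or acetal.

Step 10
Reactants: 14 (S)-4-[(7-methoxy-2,2-diphenyl-1,3-benzodioxol-5-yl)methoxy]-6-[3-methoxy-4-(pivaloyloxy)phenyl]hex-1-en-2-yl acetate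
Product: 17 (2S,6S)-2-(7-methoxy-2,2-diphenyl-1,3-benzodioxol-5-yl)-6-{2-[3-methoxy-4-(pivaloyloxy)phenyl]ethyl}tetrahydro-4H-pyran-4-one, via (E)-aryl oxocarbenium ion 15 (not isolated), via cyclised O-acetyl oxocarbenium ion 16 (not isolated)
Conditions: DDQ, 2,6-dichloropyridine, LiClO4, 4 Å MS, ClCH2CH2Cl, rt
Reagents that add atoms: none
Why: DDQ forms a charge-transfer complex with ring A, and electron transfer followed by loss of the C2 hydrogen (net hydride abstraction) gives the (E)-aryl oxocarbenium ion 15, which in the buffered, LiClO4-containing medium is captured by the tethered enol acetate before the acetyl group is shed to leave ketone 17. The reaction type is the known quinone-mediated oxidative C–H cleavage of electron-rich benzylic ethers with intramolecular enol acetate addition, a Prins-type oxocarbenium cyclisation. Ring C closes by 6-endo-trig attack of the enol acetate terminus C3 on C2. The new C2 centre is controlled by the existing (S)-C6 centre through a chair transition state in which the aryl group of the (E)-oxocarbenium ion and the C6 arylethyl chain are both equatorial, which gives the 2,6-cis (2S,6S) ring. The step needs oxidation at C2–H alone: the benzodioxole acetal keeps the ring A 4-oxygen conjugated para to C2 and has no C–H bond of its own, ring B is deactivated by its pivalate (its C8–H is para to the acyloxy group and only meta to the methoxy group), and the inductive pull of the C4 ketone protects the C2–H of the product from a second oxidation.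

Step 11
Reactants: 17 (2S,6S)-2-(7-methoxy-2,2-diphenyl-1,3-benzodioxol-5-yl)-6-{2-[3-methoxy-4-(pivaloyloxy)phenyl]ethyl}tetrahydro-4H-pyran-4-one
Product: 19 (2S,4S,6S)-2-[2-(4-hydroxy-3-methoxyphenyl)ethyl]-6-(7-methoxy-2,2-diphenyl-1,3-benzodioxol-5-yl)tetrahydro-2H-pyran-4-ol, via axial alcohol pivalate 18 (not isolated)
Conditions: LiBH(s-Bu)3, THF, −78 °C; then MeOH, K2CO3 (cat.), −78 °C to rt
Reagents that add atoms: none
Why: The bulky hydride attacks the chair ketone, locked by its two equatorial substituents, along the equatorial trajectory (steric approach control) to give the axial (4S) alcohol, and the methoxide generated on the methanol quench then removes the aryl pivalate by transesterification in the same flask.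

Step 12
Reactants: 19 (2S,4S,6S)-2-[2-(4-hydroxy-3-methoxyphenyl)ethyl]-6-(7-methoxy-2,2-diphenyl-1,3-benzodioxol-5-yl)tetrahydro-2H-pyran-4-ol
Product: 20 (2S,4S,6S)-2-(3,4-dihydroxy-5-methoxyphenyl)-6-[2-(4-hydroxy-3-methoxyphenyl)ethyl]tetrahydro-2H-pyran-4-ol
Conditions: H2 (1 atm), 10% Pd/C, EtOAc/MeOH, rt
Reagents that add atoms: none
Why: Catalytic hydrogenolysis cleaves the doubly benzylic C–O bonds of the diphenylmethylene acetal under neutral conditions that suit the air-sensitive catechol, and it should be faster than cleavage of the singly benzylic C2–O1 bond of ring C.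

Compound list
1 | eugenol (4-allyl-2-methoxyphenol) | COc1cc(CC=C)ccc1O | starting material
2 | 4-allyl-2-methoxyphenyl pivalate | COc1cc(CC=C)ccc1OC(=O)C(C)(C)C | intermediate
3 | 9-{3-[3-methoxy-4-(pivaloyloxy)phenyl]propyl}-9-borabicyclo[3.3.1]nonane | COc1cc(CCCB2C3CCCC2CCC3)ccc1OC(=O)C(C)(C)C | intermediate (not isolated)
4 | 4-(3-hydroxypropyl)-2-methoxyphenyl pivalate | COc1cc(CCCO)ccc1OC(=O)C(C)(C)C | intermediate
5 | 2-methoxy-4-(3-oxopropyl)phenyl pivalate | COc1cc(CCC=O)ccc1OC(=O)C(C)(C)C | intermediate
6 | allenylboronic acid pinacol ester | C=C=CB1OC(C)(C)C(C)(C)O1 | starting material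
7 | 2-methoxy-4-{(S)-3-[(4,4,5,5-tetramethyl-1,3,2-dioxaborolan-2-yl)oxy]hex-5-yn-1-yl}phenyl pivalate | COc1cc(CC[C@H](OB2OC(C)(C)C(C)(C)O2)CC#C)ccc1OC(=O)C(C)(C)C | intermediate (not isolated)
8 | 4-[(S)-3-hydroxyhex-5-yn-1-yl]-2-methoxyphenyl pivalate | COc1cc(CC[C@H](O)CC#C)ccc1OC(=O)C(C)(C)C | intermediate
9 | 3,4-dihydroxy-5-methoxybenzaldehyde | COc1cc(C=O)cc(O)c1O | starting material
10 | 7-methoxy-2,2-diphenyl-1,3-benzodioxole-5-carbaldehyde | COc1cc(C=O)cc2OC(c3ccccc3)(c3ccccc3)Oc12 | intermediate
11 | (7-methoxy-2,2-diphenyl-1,3-benzodioxol-5-yl)methanol | COc1cc(CO)cc2OC(c3ccccc3)(c3ccccc3)Oc12 | intermediate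
12 | (7-methoxy-2,2-diphenyl-1,3-benzodioxol-5-yl)methyl 2,2,2-trichloroacetimidate | COc1cc(COC(=N)C(Cl)(Cl)Cl)cc2OC(c3ccccc3)(c3ccccc3)Oc12 | intermediate
13 | 2-methoxy-4-{(S)-3-[(7-methoxy-2,2-diphenyl-1,3-benzodioxol-5-yl)methoxy]hex-5-yn-1-yl}phenyl pivalate | COc1cc(CC[C@H](OCc2cc(OC)c3OC(c4ccccc4)(c4ccccc4)Oc3c2)CC#C)ccc1OC(=O)C(C)(C)C | intermediate
14 | (S)-4-[(7-methoxy-2,2-diphenyl-1,3-benzodioxol-5-yl)methoxy]-6-[3-methoxy-4-(pivaloyloxy)phenyl]hex-1-en-2-yl acetate (key-step precursor) | COc1cc(CC[C@H](OCc2cc(OC)c3OC(c4ccccc4)(c4ccccc4)Oc3c2)CC(=C)OC(C)=O)ccc1OC(=O)C(C)(C)C | intermediate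
15 | (E)-aryl oxocarbenium ion from 14 (O1=C2 cation, enol acetate still pendant) | COc1cc(CC[C@@H](CC(=C)OC(C)=O)/[O+]=C/c2cc(OC)c3OC(c4ccccc4)(c4ccccc4)Oc3c2)ccc1OC(=O)C(C)(C)C | intermediate (not isolated)
16 | ring-closed (2S,6S) O-acetyl oxocarbenium ion (C4=O+–Ac) | COc1cc(CC[C@H]2CC(=[O+]C(C)=O)C[C@@H](c3cc(OC)c4OC(c5ccccc5)(c5ccccc5)Oc4c3)O2)ccc1OC(=O)C(C)(C)C | intermediate (not isolated)
17 | (2S,6S)-2-(7-methoxy-2,2-diphenyl-1,3-benzodioxol-5-yl)-6-{2-[3-methoxy-4-(pivaloyloxy)phenyl]ethyl}tetrahydro-4H-pyran-4-one (key-step product, 2,6-cis) | COc1cc(CC[C@H]2CC(=O)C[C@@H](c3cc(OC)c4OC(c5ccccc5)(c5ccccc5)Oc4c3)O2)ccc1OC(=O)C(C)(C)C | intermediate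
18 | 4-{2-[(2S,4S,6S)-4-hydroxy-6-(7-methoxy-2,2-diphenyl-1,3-benzodioxol-5-yl)tetrahydro-2H-pyran-2-yl]ethyl}-2-methoxyphenyl pivalate (axial C4–OH) | COc1cc(CC[C@H]2C[C@H](O)C[C@@H](c3cc(OC)c4OC(c5ccccc5)(c5ccccc5)Oc4c3)O2)ccc1OC(=O)C(C)(C)C | intermediate (not isolated)
19 | (2S,4S,6S)-2-[2-(4-hydroxy-3-methoxyphenyl)ethyl]-6-(7-methoxy-2,2-diphenyl-1,3-benzodioxol-5-yl)tetrahydro-2H-pyran-4-ol | COc1cc(CC[C@H]2C[C@H](O)C[C@@H](c3cc(OC)c4OC(c5ccccc5)(c5ccccc5)Oc4c3)O2)ccc1O | intermediate
20 | (2S,4S,6S)-2-(3,4-dihydroxy-5-methoxyphenyl)-6-[2-(4-hydroxy-3-methoxyphenyl)ethyl]tetrahydro-2H-pyran-4-ol (2,6-cis, C4–OH axial) | COc1cc(CC[C@H]2C[C@H](O)C[C@@H](c3cc(O)c(O)c(OC)c3)O2)ccc1O | target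

Total step count: 12 steps.
Longest linear sequence: 9 steps from eugenol (steps 1–4 and 8–12). The ring A branch (steps 5–7) joins at step 8.

Steps most likely to fail

Step 10. The hydride abstraction may be slow, the more electron-rich ring A may allow a second oxidation at C2–H of the product, and adventitious water may hydrolyse the oxocarbenium ion or the enol acetate. The fallback sets out from aldehyde 10 and comes back at ketone 17, with aldehyde 5 as the second component. Claisen–Schmidt condensation of 10 with acetone (aqueous NaOH) should give (E)-4-(7-methoxy-2,2-diphenyl-1,3-benzodioxol-5-yl)but-3-en-2-one F1. Silylation with Et3SiOTf/Et3N should give the 2-silyloxy diene (E)-triethyl{[4-(7-methoxy-2,2-diphenyl-1,3-benzodioxol-5-yl)buta-1,3-dien-2-yl]oxy}silane F2. An endo-selective asymmetric hetero-Diels–Alder reaction of F2 with 5 would then be run with the chloro chromium complex (trivalent chromium) of the tridentate Schiff base from 3-(1-adamantyl)-2-hydroxy-5-methylbenzaldehyde and cis-1-amino-2-indanol, in the enantiomeric form that leads to the (2S,6S) adduct. It should give 4-{2-[(2S,6S)-6-(7-methoxy-2,2-diphenyl-1,3-benzodioxol-5-yl)-4-(triethylsilyloxy)-3,6-dihydro-2H-pyran-2-yl]ethyl}-2-methoxyphenyl pivalate F3, and Bu4NF/AcOH in THF should release ketone 17. Here C2–O1 and C5–C6 are made by cycloaddition and both ring stereocentres are set by the catalyst.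

Step 4. Enantioselectivity may erode through the uncatalysed background addition of the allenylboronate to an unbranched aliphatic aldehyde. The fallback sets out from aldehyde 5 and comes back at alcohol 8. It changes both the nucleophile and the mode of activation: allenyltributylstannane is added to 5 under chiral Lewis acid catalysis by Ti(OiPr)4 and (R)-1,1'-bi-2-naphthol (4 Å MS, CH2Cl2, −20 °C). By analogy with the corresponding asymmetric allylation this should again favour Re-face attack and give (S)-8 after work-up.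

Step 12. Reductive cleavage of the benzylic C2–O1 bond (opening of ring C) may compete while the acetal is being hydrogenolysed, and the liberated catechol may oxidise in air. The fallback sets out from 19 and comes back at target 20. It replaces the reductive cleavage by hydrolysis: aqueous acetic acid (AcOH/H2O 4:1, THF, about 60 °C, under argon) hydrolyses the diphenylmethylene acetal to the catechol and benzophenone, with no reducing agent present.

Further compounds
F1 | step 10 | (E)-4-(7-methoxy-2,2-diphenyl-1,3-benzodioxol-5-yl)but-3-en-2-one | CC(=O)/C=C/c1cc(OC)c2OC(c3ccccc3)(c3ccccc3)Oc2c1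
F2 | step 10 | (E)-triethyl{[4-(7-methoxy-2,2-diphenyl-1,3-benzodioxol-5-yl)buta-1,3-dien-2-yl]oxy}silane | C=C(O[Si](CC)(CC)CC)/C=C/c1cc(OC)c2OC(c3ccccc3)(c3ccccc3)Oc2c1
F3 | step 10 | 4-{2-[(2S,6S)-6-(7-methoxy-2,2-diphenyl-1,3-benzodioxol-5-yl)-4-(triethylsilyloxy)-3,6-dihydro-2H-pyran-2-yl]ethyl}-2-methoxyphenyl pivalate | COc1cc(CC[C@H]2CC(O[Si](CC)(CC)CC)=C[C@@H](c3cc(OC)c4OC(c5ccccc5)(c5ccccc5)Oc4c3)O2)ccc1OC(=O)C(C)(C)C
F0 | step 4 | none | none
F0 | step 12 | none | none
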